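**Assumption:** The target's absolute configuration (drimane numbering 5S,9R,10S; 10-Me, C11 and the ring A/B oxygen face all "α" in the standard drawing with ring A on the left) is the enantiomer of the usual drimane series. It therefore needs (R)-Wieland–Miescher ketone (WMK). C8 epimers of 12–17 are carried as mixtures because C8 becomes sp² in Step 16. A commercial ketoreductase (KRED) that reduces the saturated ketone of WMK is assumed to be available from a standard screen.

## Retrosynthetic overview
1. Last steps: Mitsunobu etherification of the C11 primary alcohol with umbelliferone, then oxidation of the C3 alcohol to the ketone.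
2. The C6 ketone and the trans-decalin H-5/H-9 stereochemistry come from one hydroboration of the Δ5-ene and the 9(11)-methylene. The Δ7-en-6-one is then made by Saegusa–Ito dehydrogenation.
3. The 8-Me and 9(11)-methylene come from a C9 ketone (α-methylation, then Wittig). That ketone comes from a KRED-derived, enantio-enriched C9 carbinol.
4. Ring A is formed last in the D-proline Robinson annulation (2-methylcyclohexane-1,3-dione plus MVK), which sets C10. The 4,4-dimethyl-Δ5 unit comes from deconjugative dimethylation. All later steps are functional-group work on the decalin.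

## Route

**Step 1**
Reactants: 1 (2-methylcyclohexane-1,3-dione) + 2 (methyl vinyl ketone)
Product: 3 (2-methyl-2-(3-oxobutyl)cyclohexane-1,3-dione)
Conditions: H2O, 60 °C
Reagents that add atoms: none (MVK is reactant 2)
Why: Michael addition of the acidic dione to MVK builds the prochiral triketone; there is no stereocentre yet.

**Step 2**
Reactants: 3
Product: 4 ((R)-Wieland–Miescher ketone, (8aR)-8a-methyl-3,4,8,8a-tetrahydronaphthalene-1,6(2H,7H)-dione)
Conditions: D-proline (35 mol%), DMSO, 25 °C; then TsOH, PhH, 80 °C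
Reagents that add atoms: none
Why: In the Hajos–Parrish–Eder–Sauer–Wiechert asymmetric Robinson annulation, the D-proline enamine aldol desymmetrizes the dione and sets the quaternary C10 (R), typically in 75–90% ee.

**Step 3**
Reactants: 4
Product: 5 ((4aR,5R)-5-hydroxy-4a-methyl-4,4a,5,6,7,8-hexahydronaphthalen-2(3H)-one; C9 carbinol cis to the C10 methyl)
Conditions: KRED (NADPH-dependent ketoreductase), NADP⁺ (cat.), D-glucose, glucose dehydrogenase, KPi pH 7.0/10% DMSO, 30 °C
Reagents that add atoms: none (net H2 from glucose via NADPH)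
Why: The ketoreductase reduces only the saturated C9 ketone, delivering hydride anti to the angular methyl. It discriminates against the minor (S)-ketone, and crystallizing the ketol gives ≥99% ee. The C9 carbinol is temporary and is re-oxidized in Step 9, so only the enantiodiscrimination matters.

**Step 4**
Reactants: 5
Product: 6 (9-O-triethylsilyl ether of 5)
Conditions: TESCl, imidazole, DMF, 50 °C
Reagents that add atoms: TESCl, CC[Si](Cl)(CC)CC
Why: Silylation masks the hindered secondary alcohol so it survives the enolate alkylation in Step 5; no stereocentre is touched.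

**Step 5**
Reactants: 6
Product: 7 (9-OTES-4,4,10-trimethyl-Δ5-octalin-3-one)
Conditions: t-BuOK (3 equiv), MeI (4 equiv), t-BuOH/THF, 0 °C→rt
Reagents that add atoms: MeI, CI
Why: Deconjugative dienolate C-alkylation at C4, done twice, gives the 4,4-dimethyl-Δ5-3-ketone with no new stereocentre.

**Step 6**
Reactants: 7
Product: 8 (3-ol of 7, equatorial OH)
Conditions: NaBH4, MeOH/THF, 0 °C→rt
Reagents that add atoms: none
Why: Hydride reduction (axial attack) of the ketone gives the equatorial alcohol. This centre is re-oxidized in Step 19, so its configuration is irrelevant.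

**Step 7**
Reactants: 8
Product: 9 (3-OTBS, 9-OTES)
Conditions: TBSOTf, 2,6-lutidine, CH2Cl2, −20→0 °C
Reagents that add atoms: TBSOTf, CC(C)(C)[Si](C)(C)OS(=O)(=O)C(F)(F)F
Why: The neopentylic 3-OH needs a silyl triflate. TBS is orthogonal to the TES group and survives the later strong-base steps.

**Step 8**
Reactants: 9
Product: 10 (3-OTBS, 9-OH)
Conditions: PPTS, MeOH, 25 °C
Reagents that add atoms: none
Why: Mild acidic methanolysis cleaves the labile TES ether and leaves the hindered TBS ether.

**Step 9**
Reactants: 10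
Product: 11 (3-OTBS-4,4,10-trimethyl-Δ5-octalin-9-one)
Conditions: Dess–Martin periodinane, NaHCO3, CH2Cl2, 25 °C
Reagents that add atoms: none
Why: Dess–Martin oxidation converts the temporary C9 carbinol to the ketone and removes that stereocentre; C10 is untouched.

**Step 10**
Reactants: 11
Product: 12 (8-methyl-9-ketone; C8 epimeric mixture)
Conditions: LDA (1.2 equiv), THF, −78 °C; then MeI, DMPU, −78→0 °C
Reagents that add atoms: MeI, CI
Why: C8 is the only enolizable α-carbon, since C10 is quaternary, so kinetic enolate alkylation is regiospecific. The new C8 centre is removed in Step 16.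

**Step 11**
Reactants: 12
Product: 13 (9(11)-methylene, 8-Me, Δ5, 3-OTBS)
Conditions: Ph3P⁺CH3 Br⁻, t-BuOK, toluene, 110 °C
Reagents that add atoms: methyltriphenylphosphonium bromide, C[P+](c1ccccc1)(c1ccccc1)c1ccccc1.[Br-] (supplies the =CH2)
Why: Wittig methylenation with a small, reactive ylide is used for this hindered ketone next to a quaternary carbon.

**Step 12**
Reactants: 13
Product: 14 (6β,11-diol; H-5β, H-9β, C11 α; 3-OTBS)
Conditions: BH3·THF (6 equiv), THF, 0→60 °C; then 30% H2O2, 3 M NaOH, 0→25 °C
Reagents that add atoms: hydrogen peroxide, OO (source of the two new O atoms)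
Why: Syn hydroboration–oxidation of both alkenes occurs from the β-face, anti to the axial 10α- and 4α-methyls. This delivers the trans-fused H-5β and the axial H-9β (equatorial CH2OH) in one operation. The C6 carbinol is oxidized later.

**Step 13**
Reactants: 14
Product: 15 (11-OTBS)
Conditions: TBSCl (1.1 equiv), imidazole, DMF, 25 °C
Reagents that add atoms: TBSCl, CC(C)(C)[Si](C)(C)Cl
Why: The unhindered primary alcohol is silylated selectively over the hindered C6 secondary alcohol.

**Step 14**
Reactants: 15
Product: 16 (6-ketone)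
Conditions: Dess–Martin periodinane, NaHCO3, CH2Cl2, 25 °C
Reagents that add atoms: none
Why: Buffered oxidation gives the C6 ketone without epimerizing H-5. The trans-fused isomer is also the thermodynamic one.

**Step 15**
Reactants: 16
Product: 17 (C6–C7 TMS enol ether)
Conditions: LDA, THF, −78 °C; then TMSCl, Et3N
Reagents that add atoms: TMSCl, C[Si](C)(C)Cl
Why: Kinetic deprotonation occurs only at C7, because C5 is flanked by two quaternary carbons.

**Step 16**
Reactants: 17
Product: 18 (Δ7-en-6-one, 8-Me, 3,11-bis-OTBS)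
Conditions: Pd(OAc)2 (1.1 equiv), MeCN, 25 °C
Reagents that add atoms: none
Why: Saegusa–Ito oxidation gives the enone through Pd-enolate β-hydride elimination from C8, so the C8 epimers converge; C5 and C9 are not involved.

**Step 17**
Reactants: 18
Product: 19 (3,11-diol-6-oxo-Δ7)
Conditions: HF·pyridine, pyridine/THF, 40 °C
Reagents that add atoms: none
Why: Fluoride cleavage of both silyl ethers under non-basic conditions avoids γ-deprotonation and epimerization at C9.

**Step 18**
Reactants: 19 + 20 (umbelliferone, 7-hydroxycoumarin)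
Product: 21 (3-hydroxy-6-oxo-drim-7-en-11-yl umbelliferone ether)
Conditions: PPh3, DIAD, THF, 0→25 °C
Reagents that add atoms: none (the coumarin is reactant 20)
Why: Mitsunobu etherification is selective for the primary alcohol over the hindered C3 secondary alcohol, and C11 is not stereogenic.

**Step 19**
Reactants: 21
Product: 22 (epi-conferdione)
Conditions: Dess–Martin periodinane, NaHCO3, CH2Cl2, 25 °C
Reagents that add atoms: none
Why: Oxidation of the C3 alcohol gives the 3-ketone; the enone, coumarin lactone and all stereocentres survive.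

## Compound list
1 | 2-methylcyclohexane-1,3-dione | CC1C(=O)CCCC1=O | starting material
2 | methyl vinyl ketone | C=CC(C)=O | starting material
3 | 2-methyl-2-(3-oxobutyl)cyclohexane-1,3-dione | CC(=O)CCC1(C)C(=O)CCCC1=O | intermediate
4 | (R)-Wieland–Miescher ketone | C[C@@]12CCC(=O)C=C1CCCC2=O | intermediate
5 | (4aR,5R)-5-hydroxy-4a-methyl-hexahydronaphthalen-2(3H)-one | C[C@@]12CCC(=O)C=C1CCC[C@H]2O | intermediate
6 | 9-O-TES ether of 5 | C[C@@]12CCC(=O)C=C1CCC[C@H]2O[Si](CC)(CC)CC | intermediate
7 | 9-OTES-4,4,10-trimethyl-Δ5-octalin-3-one | C[C@@]12CCC(=O)C(C)(C)C1=CCC[C@H]2O[Si](CC)(CC)CC | intermediate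
8 | 3-hydroxy (equatorial) analogue of 7 | C[C@@]12CC[C@@H](O)C(C)(C)C1=CCC[C@H]2O[Si](CC)(CC)CC | intermediate
9 | 3-OTBS, 9-OTES analogue | C[C@@]12CC[C@@H](O[Si](C)(C)C(C)(C)C)C(C)(C)C1=CCC[C@H]2O[Si](CC)(CC)CC | intermediate
10 | 3-OTBS, 9-OH analogue | C[C@@]12CC[C@@H](O[Si](C)(C)C(C)(C)C)C(C)(C)C1=CCC[C@H]2O | intermediate
11 | 3-OTBS-Δ5-9-ketone | C[C@@]12CC[C@@H](O[Si](C)(C)C(C)(C)C)C(C)(C)C1=CCCC2=O | intermediate
12 | 8-methyl-9-ketone (C8 unspecified) | C[C@@]12CC[C@@H](O[Si](C)(C)C(C)(C)C)C(C)(C)C1=CCC(C)C2=O | intermediate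
13 | 9(11)-methylene-8-methyl-Δ5 (C8 unspecified) | C[C@@]12CC[C@@H](O[Si](C)(C)C(C)(C)C)C(C)(C)C1=CCC(C)C2=C | intermediate
14 | 6,11-diol, 3-OTBS (C8 unspecified) | C[C@@]12CC[C@@H](O[Si](C)(C)C(C)(C)C)C(C)(C)[C@H]1[C@H](O)CC(C)[C@H]2CO | intermediate
15 | 11-OTBS of 14 | C[C@@]12CC[C@@H](O[Si](C)(C)C(C)(C)C)C(C)(C)[C@H]1[C@H](O)CC(C)[C@H]2CO[Si](C)(C)C(C)(C)C | intermediate
16 | 6-ketone | C[C@@]12CC[C@@H](O[Si](C)(C)C(C)(C)C)C(C)(C)[C@H]1C(=O)CC(C)[C@H]2CO[Si](C)(C)C(C)(C)C | intermediate
17 | TMS enol ether (C6=C7) | C[C@@]12CC[C@@H](O[Si](C)(C)C(C)(C)C)C(C)(C)[C@H]1C(O[Si](C)(C)C)=CC(C)[C@H]2CO[Si](C)(C)C(C)(C)C | intermediate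
18 | 3,11-bis-OTBS-Δ7-en-6-one | C[C@@]12CC[C@@H](O[Si](C)(C)C(C)(C)C)C(C)(C)[C@H]1C(=O)C=C(C)[C@H]2CO[Si](C)(C)C(C)(C)C | intermediate
19 | 3,11-dihydroxy-drim-7-en-6-one | C[C@@]12CC[C@@H](O)C(C)(C)[C@H]1C(=O)C=C(C)[C@H]2CO | intermediate
20 | umbelliferone (7-hydroxycoumarin) | O=c1ccc2ccc(O)cc2o1 | starting material
21 | 3-hydroxy-6-oxo-drim-7-en-11-yl umbelliferone ether | C[C@@]12CC[C@@H](O)C(C)(C)[C@H]1C(=O)C=C(C)[C@H]2COc1ccc2ccc(=O)oc2c1 | intermediate
22 | epi-conferdione (5S,9R,10S) | C[C@@]12CCC(=O)C(C)(C)[C@H]1C(=O)C=C(C)[C@H]2COc1ccc2ccc(=O)oc2c1 | target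

## Totals
- Total steps: 19.
- Longest linear sequence: 19 steps (1 → 22); umbelliferone (20) is the only convergent input, at Step 18.

## Three steps most likely to fail
1. **Step 12 (double hydroboration of the hindered Δ5-ene and 9-methylene).**
   Fallback: reorder the sequence. Hydroborate the Δ5-ene of 9 alone with BH3·SMe2 at reflux, oxidize to the 6-ketone, and protect it as the 1,3-dioxolane. Then run Steps 8–11 and hydroborate only the exocyclic alkene with 9-BBN. Remove the ketal and rejoin at Step 15.
2. **Step 11 (methylenation of the ketone flanked by quaternary C10 and C8-Me).**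
   Fallback: van Leusen reductive cyanation of 12 (TosMIC, t-BuOK) to the 9-nitrile. Then DIBAL to the aldehyde, epimerization to the equatorial aldehyde with base, and NaBH4 to the C11 alcohol. This also fixes C9 thermodynamically.
3. **Step 16 (Saegusa–Ito dehydrogenation of a β-branched, hindered 6-ketone).**
   Fallback: α-selenation of the Step 15 lithium enolate (PhSeCl), then oxidative selenoxide syn-elimination (H2O2), which forms the Δ7-enone by a different mechanism.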